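The cyclohexane is cut at its C5–C6 bond, between the epoxide CH and the ring CH2 (bisabolane numbering). The unit O–C5–C6H2–C1H–C7(=C14H2) is the product pattern of a nickel-catalysed reductive diene–aldehyde coupling, so one operation closes the ring, sets C1 and C5 and reveals the exocyclic methylene. The precursor is an acyclic α,β-epoxy aldehyde carrying a 2,3-disubstituted 1,3-diene, made from an internal alkyne and ethylene by enyne metathesis and held s-cis in a seven-membered silylene ring across the two diene-flanking oxygens. A later epoxide migration moves the epoxide to C4–C5 and frees O3 for acylation.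

Key step: step 13

Remark on numbering: bisabolane numbering is used throughout. Ring: C1 (carries the side chain), C2 and C3 (acyloxy carbons), C4 (methyl-bearing epoxide carbon), C5 (epoxide CH), C6 (CH2). Side chain: C7 (=C14H2), C8 (acyloxy), C9, C10/C11 (epoxide).

Assumption: (R,R)-ProPhenol is taken as the ligand enantiomer that gives the (S)-carbinol in step 4; if the sense of induction is the opposite, (S,S)-ProPhenol is used and nothing else changes.

**Step 1**
Reactants: 1 4-methylpent-3-enoic acid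
Product: 2 N-methoxy-N,4-dimethylpent-3-enamide
Conditions: MeNH(OMe)·HCl, EDC·HCl, N-methylmorpholine, CH2Cl2, 0 °C to rt
Reagents that add atoms: N,O-dimethylhydroxylamine hydrochloride, CNOC.Cl
Why: Carbodiimide amidation to the Weinreb amide, under neutral conditions that should leave the β,γ-alkene in place.

**Step 2**
Reactants: 3 4-methylfuran-2(5H)-one
Product: 5 (2Z)-N-methoxy-N,3-dimethyl-4-(triethylsilyloxy)but-2-enamide, via hydroxy Weinreb amide 4 (not isolated)
Conditions: MeNH(OMe)·HCl, Me3Al, CH2Cl2, 0 °C to rt; aq. KNaC4H4O6 work-up; crude 4, Et3SiCl, imidazole, CH2Cl2, 0 °C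
Reagents that add atoms: N,O-dimethylhydroxylamine hydrochloride, CNOC.Cl; chlorotriethylsilane, CC[Si](Cl)(CC)CC
Why: Weinreb aminolysis of the lactone opens the ring with the Z geometry that the butenolide enforces, and immediate silylation of the primary alcohol should stop relactonisation.

**Step 3**
Reactants: 5 (2Z)-N-methoxy-N,3-dimethyl-4-(triethylsilyloxy)but-2-enamide
Product: 6 (2Z)-3-methyl-4-(triethylsilyloxy)but-2-enal
Conditions: i-Bu2AlH (1.3 equiv), THF, −78 °C; aq. KNaC4H4O6
Reagents that add atoms: none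
Why: Hydride reduction of a Weinreb amide stops at the aldehyde through the chelated hemiaminal, so the (Z)-enal should form without touching the alkene.

**Step 4**
Reactants: 6 (2Z)-3-methyl-4-(triethylsilyloxy)but-2-enal; 7 ethynyl(trimethyl)silane
Product: 9 (3S,4Z)-5-methyl-6-(triethylsilyloxy)-1-(trimethylsilyl)hex-4-en-1-yn-3-ol, via alkynylzinc 8 (not isolated)
Conditions: Me2Zn (3 equiv), 7 (3 equiv), (R,R)-ProPhenol (20 mol %), Ph3P=O (40 mol %), toluene, 4 °C
Reagents that add atoms: none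
Why: Zinc–ProPhenol asymmetric alkynylation of an α,β-unsaturated aldehyde (Trost alkynylation), in which the dinuclear zinc catalyst selects the aldehyde face and sets the carbinol that becomes C2.

**Step 5**
Reactants: 9 (3S,4Z)-5-methyl-6-(triethylsilyloxy)-1-(trimethylsilyl)hex-4-en-1-yn-3-ol
Product: 10 (1R)-1-{(2S,3R)-3-methyl-3-[(triethylsilyloxy)methyl]oxiran-2-yl}-3-(trimethylsilyl)prop-2-yn-1-ol
Conditions: mCPBA, NaHCO3, CH2Cl2, −20 to 0 °C
Reagents that add atoms: 3-chloroperoxybenzoic acid, OOC(=O)c1cccc(Cl)c1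
Why: Hydroxyl-directed peracid epoxidation (Henbest type), in which A(1,3) strain from the cis CH2OSiEt3 group holds the carbinol hydrogen in the alkene plane, so oxygen is delivered syn to OH and the threo epoxy alcohol (future C3 and C4) should form from the C2 centre.

**Step 6**
Reactants: 10 (1R)-1-{(2S,3R)-3-methyl-3-[(triethylsilyloxy)methyl]oxiran-2-yl}-3-(trimethylsilyl)prop-2-yn-1-ol
Product: 11 (1R)-1-{(2S,3R)-3-methyl-3-[(triethylsilyloxy)methyl]oxiran-2-yl}prop-2-yn-1-ol
Conditions: K2CO3 (0.2 equiv), MeOH, 0 °C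
Reagents that add atoms: none
Why: Base-catalysed methanolysis of the alkynyl C–Si bond, mild enough that the primary silyl ether and the more substituted epoxide should survive.

**Step 7**
Reactants: 11 (1R)-1-{(2S,3R)-3-methyl-3-[(triethylsilyloxy)methyl]oxiran-2-yl}prop-2-yn-1-ol; 2 N-methoxy-N,4-dimethylpent-3-enamide
Product: 13 (1R)-1-hydroxy-7-methyl-1-{(2S,3R)-3-methyl-3-[(triethylsilyloxy)methyl]oxiran-2-yl}oct-6-en-2-yn-4-one, via dilithiated alkynol 12 (not isolated)
Conditions: n-BuLi (2.1 equiv), THF, −78 °C; then 2 (1.2 equiv), −78 to −20 °C; AcOH, −78 °C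
Reagents that add atoms: none
Why: Weinreb ketone synthesis with a lithium acetylide, where the stable tetrahedral intermediate prevents over-addition and masks the acidic skipped CH2 until the cold acidic quench.

**Step 8**
Reactants: 13 (1R)-1-hydroxy-7-methyl-1-{(2S,3R)-3-methyl-3-[(triethylsilyloxy)methyl]oxiran-2-yl}oct-6-en-2-yn-4-one
Product: 14 (1R,4S)-7-methyl-1-{(2S,3R)-3-methyl-3-[(triethylsilyloxy)methyl]oxiran-2-yl}oct-6-en-2-yne-1,4-diol
Conditions: RuCl[(S,S)-TsDPEN](p-cymene) (2 mol %), i-PrOH, rt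
Reagents that add atoms: none
Why: Noyori asymmetric transfer hydrogenation of an alkynyl ketone, in which the (S,S) catalyst should give the (S)-propargylic alcohol (C8) under catalyst control.

**Step 9**
Reactants: 14 (1R,4S)-7-methyl-1-{(2S,3R)-3-methyl-3-[(triethylsilyloxy)methyl]oxiran-2-yl}oct-6-en-2-yne-1,4-diol
Product: 15 (1R,4S)-5-[(2R)-3,3-dimethyloxiran-2-yl]-1-{(2S,3R)-3-methyl-3-[(triethylsilyloxy)methyl]oxiran-2-yl}pent-2-yne-1,4-diol
Conditions: D-fructose-derived Shi ketone (30 mol %), KHSO5 (as 2KHSO5·KHSO4·K2SO4), K2CO3, Bu4NHSO4, MeCN/CH2(OMe)2/aq. Na2B4O7 buffer, 0 °C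
Reagents that add atoms: potassium peroxymonosulfate, [K+].[O-]S(=O)(=O)OO
Why: Shi asymmetric epoxidation of the only alkene, a trisubstituted one, where the chiral dioxirane should set C10 as R through the spiro transition state.

**Step 10**
Reactants: 15 (1R,4S)-5-[(2R)-3,3-dimethyloxiran-2-yl]-1-{(2S,3R)-3-methyl-3-[(triethylsilyloxy)methyl]oxiran-2-yl}pent-2-yne-1,4-diol; 16 ethene
Product: 17 (1R,4S)-5-[(2R)-3,3-dimethyloxiran-2-yl]-2,3-dimethylidene-1-{(2S,3R)-3-methyl-3-[(triethylsilyloxy)methyl]oxiran-2-yl}pentane-1,4-diol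
Conditions: second-generation Grubbs catalyst RuCl2(=CHPh)(H2IMes)(PCy3) (10 mol %), 16 (1 atm), toluene, 80 °C
Reagents that add atoms: none
Why: Cross enyne metathesis of an internal alkyne with ethylene places one methylidene on each alkyne carbon and should give the 2,3-disubstituted 1,3-diene, the propargylic hydroxyls being tolerated by this catalyst and no other alkene being present.

**Step 11**
Reactants: 17 (1R,4S)-5-[(2R)-3,3-dimethyloxiran-2-yl]-2,3-dimethylidene-1-{(2S,3R)-3-methyl-3-[(triethylsilyloxy)methyl]oxiran-2-yl}pentane-1,4-diol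
Product: 18 (4R,7S)-7-{[(2R)-3,3-dimethyloxiran-2-yl]methyl}-5,6-dimethylidene-4-{(2S,3R)-3-methyl-3-[(triethylsilyloxy)methyl]oxiran-2-yl}-2,2-di(propan-2-yl)-1,3,2-dioxasilepane
Conditions: i-Pr2Si(OTf)2 (1.1 equiv), 2,6-lutidine, CH2Cl2 (0.01 M), −40 to 0 °C
Reagents that add atoms: di(propan-2-yl)silanediyl bis(trifluoromethanesulfonate), CC(C)[Si](OS(=O)(=O)C(F)(F)F)(OS(=O)(=O)C(F)(F)F)C(C)C
Why: Cyclic silylene formation from the 1,4-diol (the only free hydroxyls) under dilution gives the seven-membered ring that later fixes the diene geometry and the open diene face for step 13.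

**Step 12**
Reactants: 18 (4R,7S)-7-{[(2R)-3,3-dimethyloxiran-2-yl]methyl}-5,6-dimethylidene-4-{(2S,3R)-3-methyl-3-[(triethylsilyloxy)methyl]oxiran-2-yl}-2,2-di(propan-2-yl)-1,3,2-dioxasilepane
Product: 19 (2S,3S)-3-[(4R,7S)-7-{[(2R)-3,3-dimethyloxiran-2-yl]methyl}-5,6-dimethylidene-2,2-di(propan-2-yl)-1,3,2-dioxasilepan-4-yl]-2-methyloxirane-2-carbaldehyde
Conditions: (COCl)2, DMSO, CH2Cl2, −78 to −40 °C; Et3N, −78 °C to rt
Reagents that add atoms: none
Why: Direct Swern oxidation of a primary triethylsilyl ether, which the chlorosulfonium reagent cleaves and oxidises in place, while the hindered secondary dialkoxysilane and both epoxides should survive.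

**Step 13**
Reactants: 19 (2S,3S)-3-[(4R,7S)-7-{[(2R)-3,3-dimethyloxiran-2-yl]methyl}-5,6-dimethylidene-2,2-di(propan-2-yl)-1,3,2-dioxasilepan-4-yl]-2-methyloxirane-2-carbaldehyde
Product: 20 (1R,2R,3S,4R,5S,8S,10R)-3,4:10,11-diepoxy-2,8-O-[di(propan-2-yl)silanediyl]bisabol-7(14)-ene-2,5,8-triol
Conditions: Ni(acac)2 (10 mol %), Et3B (3 equiv), THF (0.02 M), rt, under N2
Reagents that add atoms: none
Why: Proposed new method: zerovalent nickel (from Ni(acac)2 and Et3B) should bind the s-cis diene and the Et3B-activated aldehyde and couple them oxidatively at the unsubstituted diene terminus C6, giving an oxanickelacycle with an η3-allyl over C1–C7–C14; ethyl transfer from boron, β-hydride elimination and C–H reductive elimination at C1 then release the alcohol and the 7(14)-methylidene group. The closest known reaction type is the Ni(acac)2/Et3B homoallylation of aldehydes with 2,3-disubstituted 1,3-dienes (bond to the CH2 terminus, hydrogen to C2) and its intramolecular form with aldehydes tethered at the diene terminus; a tether on the internal diene carbon, as here, has not been described. The cyclohexane closes 6-endo with respect to the C6=C1 double bond (both diene carbons end up in the ring) through a chair in which the aldehyde oxygen and nickel bridge C5 and C1 on one face. C1 is set by hydride delivery on that face, which the dioxasilepane fixes: it holds the diene s-cis, keeps the C2–O bond near the diene plane (equatorial in the new ring) and puts the epoxy-aldehyde arm and the C9 chain on opposite diene faces, so the side chain should end trans to O2. C5 is set because the carbonyl oxygen must point to nickel, which places the new hydroxyl cis to H1 and anti to the epoxide oxygen (C=O anti to the epoxide C–O bond). The step needs terminus selectivity (C6 over C14, six- over seven-membered ring) and hydride delivery to C1 instead of C14, the latter being the normal outcome of this catalyst system.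

**Step 14**
Reactants: 20 (1R,2R,3S,4R,5S,8S,10R)-3,4:10,11-diepoxy-2,8-O-[di(propan-2-yl)silanediyl]bisabol-7(14)-ene-2,5,8-triol
Product: 22 (1R,2R,3S,4R,5S,8S,10R)-4,5:10,11-diepoxybisabol-7(14)-ene-2,3,8-triol, via isomeric epoxy triol 21 (not isolated)
Conditions: Bu4NF (3 equiv), THF, 0 °C to rt; then 0.5 M aq. NaOH, t-BuOH, rt
Reagents that add atoms: none
Why: Fluoride cleaves the dialkoxysilane, and under hydroxide the C5 alkoxide, which is trans to the epoxide, attacks C4 with inversion (Payne rearrangement); the equilibrium is expected to favour 22 (all ring substituents equatorial, hydrogen-bonded trans-2,3-diol, against an axial hydroxyl in 21) and sets C4 as in the target.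

**Step 15**
Reactants: 22 (1R,2R,3S,4R,5S,8S,10R)-4,5:10,11-diepoxybisabol-7(14)-ene-2,3,8-triol; 23 angelic acid; 24 angelic anhydride
Product: 26 (1R,2R,3S,4S,5S,8S,10R)-4,5:10,11-diepoxybisabol-7(14)-ene-2,3,8-triyl tris[(2Z)-2-methylbut-2-enoate], via mixed anhydride 25 (not isolated)
Conditions: 23 (4 equiv), 2,4,6-trichlorobenzoyl chloride (4 equiv), Et3N (5 equiv), toluene, rt; then 22 and 24 (3 equiv), toluene, 75 °C, no DMAP
Reagents that add atoms: none
Why: Yamaguchi-type acylation of all three secondary alcohols from a pool of two angeloyl donors, angelic anhydride 24 and the more electrophilic mixed anhydride 25 preformed from 23, which also re-activates by acyl exchange the angelic acid that 24 releases; the mixture is heated without a nucleophilic catalyst or strong base because these are the conditions under which angelates form without Z-to-E isomerisation to tiglates and under which the C3 hydroxyl is not deprotonated, so the epoxide should not migrate back.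

**Compound list**

1 | 4-methylpent-3-enoic acid | CC(C)=CCC(=O)O | starting material
2 | N-methoxy-N,4-dimethylpent-3-enamide | CC(C)=CCC(=O)N(C)OC | intermediate
3 | 4-methylfuran-2(5H)-one | CC1=CC(=O)OC1 | starting material
4 | (2Z)-4-hydroxy-N-methoxy-N,3-dimethylbut-2-enamide | CON(C)C(=O)/C=C(/C)CO | intermediate
5 | (2Z)-N-methoxy-N,3-dimethyl-4-(triethylsilyloxy)but-2-enamide | CON(C)C(=O)/C=C(/C)CO[Si](CC)(CC)CC | intermediate
6 | (2Z)-3-methyl-4-(triethylsilyloxy)but-2-enal | O=C/C=C(/C)CO[Si](CC)(CC)CC | intermediate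
7 | ethynyl(trimethyl)silane | C#C[Si](C)(C)C | starting material
8 | methyl[(trimethylsilyl)ethynyl]zinc | C[Zn]C#C[Si](C)(C)C | intermediate
9 | (3S,4Z)-5-methyl-6-(triethylsilyloxy)-1-(trimethylsilyl)hex-4-en-1-yn-3-ol | CC[Si](CC)(CC)OC/C(C)=C\[C@H](O)C#C[Si](C)(C)C | intermediate
10 | (1R)-1-{(2S,3R)-3-methyl-3-[(triethylsilyloxy)methyl]oxiran-2-yl}-3-(trimethylsilyl)prop-2-yn-1-ol | CC[Si](CC)(CC)OC[C@@]1(C)O[C@H]1[C@H](O)C#C[Si](C)(C)C | intermediate
11 | (1R)-1-{(2S,3R)-3-methyl-3-[(triethylsilyloxy)methyl]oxiran-2-yl}prop-2-yn-1-ol | CC[Si](CC)(CC)OC[C@@]1(C)O[C@H]1[C@H](O)C#C | intermediate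
12 | dilithium salt (O-lithium alkoxide, C-lithium acetylide) of 11 | CC[Si](CC)(CC)OC[C@@]1(C)O[C@H]1[C@H](O[Li])C#C[Li] | intermediate
13 | (1R)-1-hydroxy-7-methyl-1-{(2S,3R)-3-methyl-3-[(triethylsilyloxy)methyl]oxiran-2-yl}oct-6-en-2-yn-4-one | CC[Si](CC)(CC)OC[C@@]1(C)O[C@H]1[C@H](O)C#CC(=O)CC=C(C)C | intermediate
14 | (1R,4S)-7-methyl-1-{(2S,3R)-3-methyl-3-[(triethylsilyloxy)methyl]oxiran-2-yl}oct-6-en-2-yne-1,4-diol | CC[Si](CC)(CC)OC[C@@]1(C)O[C@H]1[C@H](O)C#C[C@@H](O)CC=C(C)C | intermediate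
15 | (1R,4S)-5-[(2R)-3,3-dimethyloxiran-2-yl]-1-{(2S,3R)-3-methyl-3-[(triethylsilyloxy)methyl]oxiran-2-yl}pent-2-yne-1,4-diol | CC[Si](CC)(CC)OC[C@@]1(C)O[C@H]1[C@H](O)C#C[C@@H](O)C[C@H]1OC1(C)C | intermediate
16 | ethene | C=C | starting material
17 | (1R,4S)-5-[(2R)-3,3-dimethyloxiran-2-yl]-2,3-dimethylidene-1-{(2S,3R)-3-methyl-3-[(triethylsilyloxy)methyl]oxiran-2-yl}pentane-1,4-diol | CC[Si](CC)(CC)OC[C@@]1(C)O[C@H]1[C@H](O)C(=C)C(=C)[C@@H](O)C[C@H]1OC1(C)C | intermediate
18 | (4R,7S)-7-{[(2R)-3,3-dimethyloxiran-2-yl]methyl}-5,6-dimethylidene-4-{(2S,3R)-3-methyl-3-[(triethylsilyloxy)methyl]oxiran-2-yl}-2,2-di(propan-2-yl)-1,3,2-dioxasilepane | CC[Si](CC)(CC)OC[C@@]1(C)O[C@H]1[C@@H]3O[Si](C(C)C)(C(C)C)O[C@@H](C[C@H]2OC2(C)C)C(=C)C3=C | intermediate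
19 | (2S,3S)-3-[(4R,7S)-7-{[(2R)-3,3-dimethyloxiran-2-yl]methyl}-5,6-dimethylidene-2,2-di(propan-2-yl)-1,3,2-dioxasilepan-4-yl]-2-methyloxirane-2-carbaldehyde | O=C[C@@]1(C)O[C@H]1[C@@H]3O[Si](C(C)C)(C(C)C)O[C@@H](C[C@H]2OC2(C)C)C(=C)C3=C | intermediate
20 | (1R,2R,3S,4R,5S,8S,10R)-3,4:10,11-diepoxy-2,8-O-[di(propan-2-yl)silanediyl]bisabol-7(14)-ene-2,5,8-triol (cyclohexane fused to the dioxasilepane at C1–C2; free 5-OH) | C=C1[C@H](C[C@H]2OC2(C)C)O[Si](C(C)C)(C(C)C)O[C@H]2[C@@H]3O[C@]3(C)[C@@H](O)C[C@H]12 | intermediate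
21 | (1R,2R,3S,4R,5S,8S,10R)-3,4:10,11-diepoxybisabol-7(14)-ene-2,5,8-triol | C=C([C@H](C[C@H]1OC1(C)C)O)[C@H]1C[C@H](O)[C@@]2(C)O[C@H]2[C@@H]1O | intermediate
22 | (1R,2R,3S,4R,5S,8S,10R)-4,5:10,11-diepoxybisabol-7(14)-ene-2,3,8-triol | C=C([C@H](C[C@H]1OC1(C)C)O)[C@H]1C[C@@H]2O[C@]2(C)[C@@H](O)[C@@H]1O | intermediate
23 | angelic acid, (2Z)-2-methylbut-2-enoic acid | C/C=C(/C)C(=O)O | starting material
24 | angelic anhydride, (2Z)-2-methylbut-2-enoic anhydride | C/C=C(/C)C(=O)OC(=O)/C(C)=C\C | starting material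
25 | (2Z)-2-methylbut-2-enoic 2,4,6-trichlorobenzoic anhydride | C/C=C(/C)C(=O)OC(=O)c1c(Cl)cc(Cl)cc1Cl | intermediate
26 | (1R,2R,3S,4S,5S,8S,10R)-4,5:10,11-diepoxybisabol-7(14)-ene-2,3,8-triyl tris[(2Z)-2-methylbut-2-enoate] | C=C([C@H](C[C@H]1OC1(C)C)OC(=O)/C(C)=C\C)[C@H]1C[C@@H]2O[C@]2(C)[C@@H](OC(=O)/C(C)=C\C)[C@@H]1OC(=O)/C(C)=C\C | target

Total step count: 15. Longest linear sequence: 14 steps (3 to 26, steps 2–15); step 1 is a one-step side branch that joins at step 7.

**Steps most likely to fail**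

Step 13. The oxidative cyclisation through the internal-carbon tether may not compete with diene oligomerisation or ethyl transfer to the aldehyde, hydride may be delivered to C14 instead of C1, or the ring may close on the other diene face. The fallback uses known reactions only and closes the ring at C1–C6 after the C5–C6 bond has been made by a Grignard addition. It sets out from 15: silylation with t-BuMe2SiCl and imidazole in DMF gives the bis-silyl ether F1, and direct Swern oxidation of the primary triethylsilyl ether gives the alkynyl epoxy aldehyde F2. CH2=CHMgBr then gives the (5S)-vinyl carbinol F3 mixed with its (5R)-epimer F4. Dess–Martin oxidation of the mixture gives the vinyl ketone F5, which (R)-Me-CBS oxazaborolidine with BH3·SMe2 (the quaternary epoxide carbon acting as the large group) should return as F3 alone. Ring-closing enyne metathesis (second-generation Grubbs catalyst RuCl2(=CHPh)(H2IMes)(PCy3), ethylene atmosphere) should give the cyclohexadienol F6. Hydroxyl-directed hydrogenation with [Ir(cod)(PCy3)(py)]PF6 and one equivalent of H2 should saturate the C1=C6 bond from the face of the C5 hydroxyl, ahead of the C7=C14 alkene that is shielded by the C8 silyl ether, to give the bis-silyl ether F7. Bu4NF then gives 21, where the route is rejoined and carried on with the hydroxide treatment of step 14.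

Step 14. The epoxide migration is an equilibrium and may stop at a mixture with 21, or drift to the 2,3-epoxide through attack of the C2 alkoxide. The fallback makes the oxygen transposition irreversible and sets out from 20: Dess–Martin oxidation gives the epoxy ketone F8, and Wharton transposition (N2H4·H2O, AcOH, MeOH) should give the allylic alcohol F9 with the C4=C5 alkene and the 3-hydroxyl in the configuration of the former epoxide C3–O bond. Bu4NF gives the triol F10, and acylation as in step 15 gives the tris-angelate F11. mCPBA should then epoxidise the only electron-rich trisubstituted alkene anti to the allylic C3 angelate and give 26, where the route is rejoined.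

Step 15. Acylation may stay incomplete at the hindered C3 hydroxyl, and the angeloyl group may isomerise from Z to E during activation. The fallback builds the Z double bonds on the esters and sets out from 22: acylation with 2-[bis(2,2,2-trifluoroethoxy)phosphoryl]propanoic acid (EDC·HCl, DMAP, CH2Cl2) gives the tris-phosphonate F12. A threefold Still–Gennari olefination with acetaldehyde (KN(SiMe3)2, 18-crown-6, THF, −78 °C) should then give 26, where the route is rejoined.

**Further compounds**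

F1 | step 13 | 1,4-bis-O-(tert-butyldimethylsilyl) ether of 15 | CC[Si](CC)(CC)OC[C@@]1(C)O[C@H]1[C@H](O[Si](C)(C)C(C)(C)C)C#C[C@@H](O[Si](C)(C)C(C)(C)C)C[C@H]1OC1(C)C
F2 | step 13 | (2S,3S)-3-{(1R,4S)-1,4-bis(tert-butyldimethylsilyloxy)-5-[(2R)-3,3-dimethyloxiran-2-yl]pent-2-yn-1-yl}-2-methyloxirane-2-carbaldehyde | O=C[C@@]1(C)O[C@H]1[C@H](O[Si](C)(C)C(C)(C)C)C#C[C@@H](O[Si](C)(C)C(C)(C)C)C[C@H]1OC1(C)C
F3 | step 13 | (5S)-vinyl carbinol from F2 (1-(oxiran-2-yl)prop-2-en-1-ol, future C5–OH anti to the epoxide oxygen) | C=C[C@H](O)[C@@]1(C)O[C@H]1[C@H](O[Si](C)(C)C(C)(C)C)C#C[C@@H](O[Si](C)(C)C(C)(C)C)C[C@H]1OC1(C)C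
F4 | step 13 | (5R)-epimer of F3 | C=C[C@@H](O)[C@@]1(C)O[C@H]1[C@H](O[Si](C)(C)C(C)(C)C)C#C[C@@H](O[Si](C)(C)C(C)(C)C)C[C@H]1OC1(C)C
F5 | step 13 | vinyl ketone from F3 and F4 (1-(oxiran-2-yl)prop-2-en-1-one) | C=CC(=O)[C@@]1(C)O[C@H]1[C@H](O[Si](C)(C)C(C)(C)C)C#C[C@@H](O[Si](C)(C)C(C)(C)C)C[C@H]1OC1(C)C
F6 | step 13 | 2,8-bis-O-(tert-butyldimethylsilyl)-3,4:10,11-diepoxybisabola-1(6),7(14)-diene-2,5,8-triol | C=C([C@H](C[C@H]1OC1(C)C)O[Si](C)(C)C(C)(C)C)C1=C[C@H](O)[C@@]2(C)O[C@H]2[C@@H]1O[Si](C)(C)C(C)(C)C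
F7 | step 13 | 2,8-bis-O-(tert-butyldimethylsilyl) ether of 21 | C=C([C@H](C[C@H]1OC1(C)C)O[Si](C)(C)C(C)(C)C)[C@H]1C[C@H](O)[C@@]2(C)O[C@H]2[C@@H]1O[Si](C)(C)C(C)(C)C
F8 | step 14 | 5-ketone of 20 (3,4-epoxy-5-oxo compound, silylene retained) | C=C1[C@H](C[C@H]2OC2(C)C)O[Si](C(C)C)(C(C)C)O[C@H]2[C@@H]3O[C@]3(C)C(=O)C[C@H]12
F9 | step 14 | 2,8-O-[di(propan-2-yl)silanediyl]-10,11-epoxybisabola-4,7(14)-diene-2,3,8-triol (free 3-OH) | C=C1[C@H](C[C@H]2OC2(C)C)O[Si](C(C)C)(C(C)C)O[C@H]2[C@H](O)C(C)=CC[C@H]12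
F10 | step 14 | (1R,2R,3R,8S,10R)-10,11-epoxybisabola-4,7(14)-diene-2,3,8-triol | C=C([C@H](C[C@H]1OC1(C)C)O)[C@H]1CC=C(C)[C@@H](O)[C@@H]1O
F11 | step 14 | tris[(2Z)-2-methylbut-2-enoate] of F10 | C=C([C@H](C[C@H]1OC1(C)C)OC(=O)/C(C)=C\C)[C@H]1CC=C(C)[C@@H](OC(=O)/C(C)=C\C)[C@@H]1OC(=O)/C(C)=C\C
F12 | step 15 | tris{2-[bis(2,2,2-trifluoroethoxy)phosphoryl]propanoate} of 22 | C=C([C@H](C[C@H]1OC1(C)C)OC(=O)C(C)P(=O)(OCC(F)(F)F)OCC(F)(F)F)[C@H]1C[C@@H]2O[C@]2(C)[C@@H](OC(=O)C(C)P(=O)(OCC(F)(F)F)OCC(F)(F)F)[C@@H]1OC(=O)C(C)P(=O)(OCC(F)(F)F)OCC(F)(F)F
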